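**Assumption:** kazinol C has no stereocentre and no E/Z-stereogenic alkene, so there is no enantiomer to select; the route targets the single achiral structure.

**Retrosynthetic overview**
1. Last step: global removal of four MOM ethers.
2. Key disconnection: one three-component Pd/norbornene (Catellani-type) event on ring B. Ortho C–H alkylation makes the aryl–CH2 bond of the 1,3-diarylpropane, and ipso prenylation makes the adjacent aryl–prenyl bond (aryl iodide + alkyl iodide + prenylboronate).
3. Ring-A partner (alkyl iodide): resorcinol → bis-MOM → 4,6-dibromide → mono Br/Li exchange and oxetane opening → branch-selective Suzuki reverse prenylation → Appel iodination.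
4. Ring-B partner (aryl iodide): catechol → bis-MOM → 4-bromide → metalation between OMOM and Br, Cu-mediated prenylation → Br-to-I exchange.
5. No ring is constructed: both benzene rings come from resorcinol and catechol, and all C5 units come from prenyl halides.

**Route**

Step 1
Reactants: 1, prenyl chloride (1-chloro-3-methylbut-2-ene)
Product: 2, prenylboronic acid pinacol ester (4,4,5,5-tetramethyl-2-(3-methylbut-2-en-1-yl)-1,3,2-dioxaborolane)
Conditions: B2pin2 (1.1 equiv), Pd2(dba)3 (1 mol %), THF, 60 °C
Reagents that add atoms: bis(pinacolato)diboron, CC1(C)OB(OC1(C)C)B1OC(C)(C)C(C)(C)O1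
Why: Pd-catalysed allylic borylation; the π-prenyl-Pd intermediate transmetalates with the diboron and forms the C–B bond at the unhindered CH2 terminus, giving the linear boronate.

Step 2
Reactants: 3, resorcinol
Product: 4, 1,3-bis(methoxymethoxy)benzene
Conditions: MOMCl (2.5 equiv), i-Pr2NEt, CH2Cl2, 0 °C → rt
Reagents that add atoms: chloromethyl methyl ether, COCCl
Why: Standard phenol O-alkylation (acetal protection); MOM is base- and organolithium-stable and later serves as a coordinating group.

Step 3
Reactants: 4, 1,3-bis(methoxymethoxy)benzene
Product: 5, 1,5-dibromo-2,4-bis(methoxymethoxy)benzene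
Conditions: NBS (2.05 equiv), MeCN, 0 °C → rt
Reagents that add atoms: N-bromosuccinimide, O=C1CCC(=O)N1Br
Why: Electrophilic aromatic bromination; the two equivalent positions para to one oxygen and ortho to the other react, while the hindered position between the oxygens does not, and neutral NBS spares the MOM acetals.

Step 4
Reactants: 5, 1,5-dibromo-2,4-bis(methoxymethoxy)benzene; 6, oxetane
Product: 7, 3-[5-bromo-2,4-bis(methoxymethoxy)phenyl]propan-1-ol
Conditions: n-BuLi (1.0 equiv), THF, −78 °C; then 6, BF3·OEt2, −78 °C
Reagents that add atoms: none (oxetane is reactant 6)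
Why: Mono Br/Li exchange desymmetrises the dibromide (a second exchange on the aryl anion is disfavoured, and the meta bromide cannot give an aryne); BF3-activated oxetane ring opening by the aryllithium installs the three-carbon chain.

Step 5
Reactants: 7, 3-[5-bromo-2,4-bis(methoxymethoxy)phenyl]propan-1-ol; 2, prenylboronic acid pinacol ester
Product: 8, 3-[2,4-bis(methoxymethoxy)-5-(2-methylbut-3-en-2-yl)phenyl]propan-1-ol
Conditions: 2 (1.5 equiv), [Pd(allyl)Cl]2 (2 mol %), t-BuXPhos (4–5 mol %), aq K3PO4, MeCN, 70 °C
Reagents that add atoms: none (2 is a numbered reactant)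
Why: Ligand-controlled γ-selective Suzuki–Miyaura allylation; SE2′ transmetalation puts Pd on the tertiary carbon and the very bulky ligand forces reductive elimination before σ–π–σ isomerisation, giving the 1,1-dimethylallyl group, with the free primary alcohol tolerated.

Step 6
Reactants: 8, 3-[2,4-bis(methoxymethoxy)-5-(2-methylbut-3-en-2-yl)phenyl]propan-1-ol
Product: 9, 1-(3-iodopropyl)-2,4-bis(methoxymethoxy)-5-(2-methylbut-3-en-2-yl)benzene
Conditions: PPh3, imidazole, I2 (premixed), CH2Cl2, 0 °C → rt
Reagents that add atoms: iodine, II
Why: Appel iodination of a primary alcohol; the buffered, preformed phosphonium iodide leaves the MOM acetals and the hindered vinyl group untouched.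

Step 7
Reactants: 10, catechol
Product: 11, 1,2-bis(methoxymethoxy)benzene
Conditions: MOMCl (2.5 equiv), i-Pr2NEt, CH2Cl2, 0 °C → rt, under Ar
Reagents that add atoms: chloromethyl methyl ether, COCCl
Why: Phenol O-alkylation (acetal protection); it masks the oxidation-prone catechol and provides the metalation-directing group.

Step 8
Reactants: 11, 1,2-bis(methoxymethoxy)benzene
Product: 12, 4-bromo-1,2-bis(methoxymethoxy)benzene
Conditions: NBS (1.0 equiv), MeCN, 0 °C → rt
Reagents that add atoms: N-bromosuccinimide, O=C1CCC(=O)N1Br
Why: Electrophilic aromatic bromination para to an alkoxy group, as for veratrole; one equivalent avoids the 4,5-dibromide.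

Step 9
Reactants: 12, 4-bromo-1,2-bis(methoxymethoxy)benzene; 13, prenyl bromide (1-bromo-3-methylbut-2-ene)
Product: 14, 1-bromo-3,4-bis(methoxymethoxy)-2-(3-methylbut-2-en-1-yl)benzene
Conditions: LiTMP (1.1 equiv), THF, −78 °C; CuBr·SMe2 (1.1 equiv), −78 → −40 °C; 13 (1.5 equiv), −40 °C → rt
Reagents that add atoms: none (13 is a numbered reactant)
Why: Directed ortho-metalation by a non-nucleophilic amide base at the doubly activated C–H between OMOM and Br (no Br/Li exchange, aryne-stable at −78 °C), then SN2 allylation of the hindered arylcopper at the primary carbon of prenyl bromide to give the linear prenyl group.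

Step 10
Reactants: 14, 1-bromo-3,4-bis(methoxymethoxy)-2-(3-methylbut-2-en-1-yl)benzene
Product: 15, 1-iodo-3,4-bis(methoxymethoxy)-2-(3-methylbut-2-en-1-yl)benzene
Conditions: NaI (2 equiv), CuI (10 mol %), trans-N,N′-dimethylcyclohexane-1,2-diamine (20 mol %), dioxane, 110 °C
Reagents that add atoms: sodium iodide, [Na+].[I-]
Why: Copper-catalysed aromatic Finkelstein halogen exchange, driven by NaBr precipitation, gives the aryl iodide needed for clean Pd(0) oxidative addition in the next step.

Step 11
Reactants: 15, 1-iodo-3,4-bis(methoxymethoxy)-2-(3-methylbut-2-en-1-yl)benzene (1.0 equiv); 9, 1-(3-iodopropyl)-2,4-bis(methoxymethoxy)-5-(2-methylbut-3-en-2-yl)benzene (1.3 equiv); 2, prenylboronic acid pinacol ester (2 equiv)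
Product: 16, 1-{3-[2,4-bis(methoxymethoxy)-5-(2-methylbut-3-en-2-yl)phenyl]propyl}-4,5-bis(methoxymethoxy)-2,3-bis(3-methylbut-2-en-1-yl)benzene (tetra-MOM kazinol C)
Conditions: Pd(OAc)2 (10 mol %), P(2-furyl)3 (25 mol %), norbornene (2 equiv), Cs2CO3 (3 equiv), H2O (5 equiv), MeCN, 80 °C; 2 added by syringe pump over 6 h
Reagents that add atoms: none (all three partners are numbered reactants)
Why: Proposed new method: oxidative addition of 15, norbornene insertion and ortho C–H palladation give the aryl-norbornyl palladacycle, which adds primary iodide 9 (Pd(II)/Pd(IV)) and reductively eliminates to form the aryl–CH2 bond; the now 2,6-disubstituted aryl extrudes norbornene, and the resulting aryl-Pd(II) is intercepted by prenylboronate 2 (SE2′ transmetalation, σ–π–σ equilibration), with C–C reductive elimination at the unhindered CH2 terminus enforced by the two flanking ortho groups, while slow addition of 2 suppresses premature direct Suzuki coupling and the hindered unactivated vinyl group of 9 is expected to be too slow a Heck acceptor to compete. Closest known reaction types: Catellani ortho-alkylation with ipso-Suzuki termination by arylboronic acids, and linear-selective Pd-catalysed coupling of prenylboron reagents with aryl halides; an allyl/prenylboron ipso termination in this manifold has not been demonstrated.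

Step 12
Reactants: 16, tetra-MOM kazinol C
Product: 17, kazinol C (5-{3-[2,4-dihydroxy-5-(2-methylbut-3-en-2-yl)phenyl]propyl}-3,4-bis(3-methylbut-2-en-1-yl)benzene-1,2-diol)
Conditions: 3 M aq HCl, MeOH/THF (degassed), 40 °C, under Ar; stop at full conversion, NaHCO3 work-up
Reagents that add atoms: none
Why: Acid-catalysed acetal hydrolysis removes all four aryl MOM ethers; the mild, short, oxygen-free conditions are intended to keep the prenyl and 1,1-dimethylallyl groups from cyclising onto the neighbouring phenols and the catechol from oxidising.

**Compound list**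
1 | prenyl chloride (1-chloro-3-methylbut-2-ene) | CC(C)=CCCl | starting material
2 | prenylboronic acid pinacol ester | CC(C)=CCB1OC(C)(C)C(C)(C)O1 | intermediate
3 | resorcinol | Oc1cccc(O)c1 | starting material
4 | 1,3-bis(methoxymethoxy)benzene | COCOc1cccc(OCOC)c1 | intermediate
5 | 1,5-dibromo-2,4-bis(methoxymethoxy)benzene | COCOc1cc(OCOC)c(Br)cc1Br | intermediate
6 | oxetane | C1COC1 | starting material
7 | 3-[5-bromo-2,4-bis(methoxymethoxy)phenyl]propan-1-ol | OCCCc1cc(Br)c(OCOC)cc1OCOC | intermediate
8 | 3-[2,4-bis(methoxymethoxy)-5-(2-methylbut-3-en-2-yl)phenyl]propan-1-ol | OCCCc1cc(C(C)(C)C=C)c(OCOC)cc1OCOC | intermediate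
9 | 1-(3-iodopropyl)-2,4-bis(methoxymethoxy)-5-(2-methylbut-3-en-2-yl)benzene | ICCCc1cc(C(C)(C)C=C)c(OCOC)cc1OCOC | intermediate
10 | catechol | Oc1ccccc1O | starting material
11 | 1,2-bis(methoxymethoxy)benzene | COCOc1ccccc1OCOC | intermediate
12 | 4-bromo-1,2-bis(methoxymethoxy)benzene | COCOc1ccc(Br)cc1OCOC | intermediate
13 | prenyl bromide (1-bromo-3-methylbut-2-ene) | CC(C)=CCBr | starting material
14 | 1-bromo-3,4-bis(methoxymethoxy)-2-(3-methylbut-2-en-1-yl)benzene | COCOc1ccc(Br)c(CC=C(C)C)c1OCOC | intermediate
15 | 1-iodo-3,4-bis(methoxymethoxy)-2-(3-methylbut-2-en-1-yl)benzene | COCOc1ccc(I)c(CC=C(C)C)c1OCOC | intermediate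
16 | tetra-MOM kazinol C | C=CC(C)(C)c1cc(CCCc2cc(OCOC)c(OCOC)c(CC=C(C)C)c2CC=C(C)C)c(OCOC)cc1OCOC | intermediate
17 | kazinol C | C=CC(C)(C)c1cc(CCCc2cc(O)c(O)c(CC=C(C)C)c2CC=C(C)C)c(O)cc1O | target

**Totals**
Total step count: 12.
Longest linear sequence: 7 steps (steps 2, 3, 4, 5, 6, 11, 12, from resorcinol).

**Three steps most likely to fail**
1. Step 11 (proposed new three-component ortho-alkylation/ipso-prenylation). Main risks are premature Suzuki coupling of 15 with 2, α/γ scrambling of the prenyl transfer, and Heck termination on the vinyl group of 9. Fallback with known chemistry: prepare 1,2-dibromo-4,5-bis(methoxymethoxy)-3-(3-methylbut-2-en-1-yl)benzene (11 with 2 equiv NBS, then the step 9 protocol) and run two conventional couplings in sequence. First, a Negishi sp3–sp2 coupling of the alkylzinc from 9 (Zn, LiCl) at the less hindered C–Br; second, a linear-selective Pd-catalysed prenylation at the remaining hindered C–Br.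
2. Step 5 (γ-selective reverse prenylation). The branched:linear ratio may erode when forming a quaternary carbon next to an ortho-OMOM group. Fallback: build the 1,1-dimethylallyl group stepwise on the TBS ether of 7 by Pd-catalysed α-arylation of methyl isobutyrate enolate, DIBAL-H reduction to the aldehyde, and Wittig methylenation.
3. Step 12 (global MOM removal). Acid may cyclise an ortho-prenyl phenol to a chroman, or the reverse-prenyl phenol to a dihydrobenzofuran. Fallback: change the protecting-group strategy to SEM ethers from steps 2 and 7 onward (the same directing ability in the lithiation steps), so the final unmasking is fluoride-mediated (TBAF, DMPU) and not protic acid.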